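**Retrosynthetic overview**

- The all-E, C2-symmetric C40 tetrol is cut at both ring–alkyne bonds, C6–C7 and C6'–C7' (C(sp2)–C(sp)). This gives two copies of one C9 ring enol triflate and one C22 heptaene-1,17-diyne, carried as its bis(trimethylsilyl) derivative.
- Enabling feature: the C2 axis through C15=C15' makes the two ring–alkyne bonds equivalent. In each cyclohexene ring, C6 is the enol carbon of the C5=C6 bond and sits next to the quaternary C1 (CMe2), so a C6 ketone can enolise only toward C5 and gives a single enol triflate. The key step is a one-flask desilylation and twofold Sonogashira coupling with the unprotected diol triflate, and it ends the synthesis.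
- Ring piece: ketoisophorone already holds ring carbons C1–C6, so no carbocycle is built. C3 is set by asymmetric transfer hydrogenation, C4 (trans) by anti nucleophilic epoxidation and SmI2 opening. The only ring closed is a temporary trans-fused dioxolane (step 5, opened in step 7), which holds the C4–O bond against β-elimination during triflation.
- Chain piece: twofold Horner–Wadsworth–Emmons reaction of the C10 trienedial with a C6 silyl-enyne phosphonate forms C11=C12 and C11'=C12'.

Key step: step 12

Remark: atom numbers in the overview and in the Why lines are carotenoid numbers (ring C1 = CMe2, C2 = CH2, C3 and C4 = carbinol carbons, C5 = methyl-bearing alkene carbon, C6 = alkene carbon carrying the chain; chain C7≡C8 up to C15; primes for the second half). Compounds 1, 9 and 14 are assumed to be purchasable.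

**Route**

Step 1
Reactants: 1 ketoisophorone (2,6,6-trimethylcyclohex-2-ene-1,4-dione)
Product: 2 (S)-phorenol, (4S)-4-hydroxy-2,6,6-trimethylcyclohex-2-en-1-one
Conditions: RuCl[(S,S)-TsDPEN](p-cymene) (1 mol %), KOH (2 mol %), iPrOH, rt
Reagents that add atoms: none
Why: Noyori asymmetric transfer hydrogenation should reduce only the unhindered C3 carbonyl (the C6 carbonyl lies between the quaternary C1 and the methylated C5), and the (S,S) ligand is expected to deliver hydride through the six-membered metal–ligand bifunctional transition state to the face that gives the (S)-carbinol, the C4=C5 π bond taking the role that an aryl group plays in aryl ketones.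

Step 2
Reactants: 2 (S)-phorenol
Product: 3 (4S)-4-[(2-methoxypropan-2-yl)oxy]-2,6,6-trimethylcyclohex-2-en-1-one
Conditions: 2-methoxypropene (3 equiv), PPTS (2 mol %), CH2Cl2, 0 °C; Et3N quench
Reagents that add atoms: 2-methoxypropene, COC(C)=C
Why: Acid-catalysed addition of the alcohol to the enol ether (mixed-ketal formation) gives a bulky, base-stable ether whose ketal carbon is reused for the dioxolane in step 5, and no stereocentre is touched.

Step 3
Reactants: 3 (4S)-4-[(2-methoxypropan-2-yl)oxy]-2,6,6-trimethylcyclohex-2-en-1-one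
Product: 4 (1R,5S,6R)-5-[(2-methoxypropan-2-yl)oxy]-1,3,3-trimethyl-7-oxabicyclo[4.1.0]heptan-2-one (oxirane trans to the ether)
Conditions: H2O2 (30 % aq.), NaOH (0.3 equiv), MeOH, 0 °C
Reagents that add atoms: hydrogen peroxide, OO
Why: In this Weitz–Scheffer nucleophilic epoxidation, hydroperoxide should add to the β-carbon C4 on the face anti to the neighbouring C3 ketal ether and the enolate closes the oxirane on that same face, so the new C4–O bond is trans to the C3–O bond (C5 is set at the same time and is erased in step 6).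

Step 4
Reactants: 4 epoxy ketone
Product: 5 (3S,4S)-3-hydroxy-4-[(2-methoxypropan-2-yl)oxy]-2,6,6-trimethylcyclohexan-1-one (mixture of C2 epimers)
Conditions: SmI2 (2.2 equiv), THF/MeOH, −90 °C; pH 7 buffer
Reagents that add atoms: none
Why: SmI2 reduction of an α,β-epoxy ketone (ketyl formation, cleavage of the Cα–O bond at C5, protonation by methanol) leaves the C4–O bond untouched, so the trans C3/C4 relationship is retained and the epimer mixture at C5 is of no consequence.

Step 5
Reactants: 5 hydroxy ketal ketone
Product: 6 (3aS,7aS)-2,2,4,6,6-pentamethylhexahydro-1,3-benzodioxol-5-one (trans-fused acetonide, mixture of C4 epimers)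
Conditions: PPTS (5 mol %), 5 Å molecular sieves, CH2Cl2, rt
Reagents that add atoms: none
Why: In this acid-catalysed intramolecular transketalisation, loss of methanol from the mixed ketal gives an oxocarbenium ion that the adjacent C4 hydroxyl captures (5-exo-trig), which should close the trans-fused dioxolane with both C–O bonds equatorial while the sieves take up methanol.

Step 6
Reactants: 6 trans-fused acetonide ketone
Product: 7 (3aS,7aS)-2,2,4,6,6-pentamethyl-3a,6,7,7a-tetrahydro-1,3-benzodioxol-5-yl trifluoromethanesulfonate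
Conditions: KN(SiMe3)2 (1.2 equiv), THF, −78 °C; Comins' reagent (1.3 equiv), −78 to −40 °C
Reagents that add atoms: N-(5-chloropyridin-2-yl)-1,1,1-trifluoro-N-[(trifluoromethyl)sulfonyl]methanesulfonamide (Comins' reagent), FC(F)(F)S(=O)(=O)N(c1ccc(Cl)cn1)S(=O)(=O)C(F)(F)F
Why: The ketone can enolise only toward C5 because C1 is quaternary, and the potassium enolate is O-sulfonylated (enol triflate formation), while the trans-fused dioxolane holds the β C4–O bond near the enolate plane, where it overlaps poorly with the enolate π system, so that E1cB loss of the C4 oxygen is disfavoured.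

Step 7
Reactants: 7 acetonide enol triflate
Product: 8 (3S,4S)-3,4-dihydroxy-2,6,6-trimethylcyclohex-1-en-1-yl trifluoromethanesulfonate
Conditions: AcOH/H2O/THF (3:1:1), 40 °C
Reagents that add atoms: none
Why: Acid hydrolysis of the strained trans-fused acetonide should be fast under conditions that leave the enol triflate (electron-poor alkene, acid-stable S–O bond) and both carbinol centres untouched.

Step 8
Reactants: 9 (E)-3-methylpent-2-en-4-yn-1-ol
Product: 11 (E)-3-methyl-5-(trimethylsilyl)pent-2-en-4-yn-1-ol, via bis-silyl ether 10 (not isolated)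
Conditions: n-BuLi (2.1 equiv), THF, −78 °C; Me3SiCl (2.3 equiv), −78 °C to rt; then 1 M aq. HCl, rt
Reagents that add atoms: chlorotrimethylsilane, C[Si](C)(C)Cl
Why: Double deprotonation (alkoxide and acetylide) and silylation give the bis-silyl compound, and the acid-labile O–Si bond is then hydrolysed selectively on work-up while the C(sp)–Si bond and the E double bond stay intact.

Step 9
Reactants: 11 (E)-3-methyl-5-(trimethylsilyl)pent-2-en-4-yn-1-ol
Product: 12 [(E)-5-bromo-3-methylpent-3-en-1-yn-1-yl]trimethylsilane
Conditions: CBr4, PPh3, CH2Cl2, 0 °C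
Reagents that add atoms: carbon tetrabromide, BrC(Br)(Br)Br
Why: The Appel bromination converts the primary allylic alcohol to the bromide under neutral conditions by SN2 displacement of the alkoxyphosphonium ion, without allylic transposition or E/Z change.

Step 10
Reactants: 12 allylic bromide
Product: 13 diethyl [(E)-3-methyl-5-(trimethylsilyl)pent-2-en-4-yn-1-yl]phosphonate
Conditions: P(OEt)3 (neat), 100 °C
Reagents that add atoms: triethyl phosphite, CCOP(OCC)OCC
Why: The Michaelis–Arbuzov reaction (SN2 attack of phosphorus on the primary allylic bromide, then dealkylation by bromide) should give the allylic phosphonate with the E-enyne retained.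

Step 11
Reactants: 13 phosphonate (2.2 equiv); 14 (2E,4E,6E)-2,7-dimethylocta-2,4,6-trienedial
Product: 15 (3E,5E,7E,9E,11E,13E,15E)-3,7,12,16-tetramethyl-1,18-bis(trimethylsilyl)octadeca-3,5,7,9,11,13,15-heptaene-1,17-diyne
Conditions: NaN(SiMe3)2 (2.2 equiv), THF, −78 °C; then 14, −78 to 0 °C, dark
Reagents that add atoms: none
Why: In this twofold Horner–Wadsworth–Emmons olefination the phosphonate-stabilised allyl anion adds through its α-carbon to each enal carbonyl and syn-elimination from the equilibrated oxaphosphetane should give the E C11=C12 and C11'=C12' bonds, while the low temperature limits rotation about C9–C10 in the anion.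

Step 12
Reactants: 15 bis(trimethylsilyl) heptaene-diyne (1 equiv); 8 diol enol triflate (2.4 equiv)
Product: 18 (all-E)-(3S,4S,3'S,4'S)-7,8,7',8'-tetradehydro-β,β-carotene-3,4,3',4'-tetrol, via free heptaene-diyne 16 (not isolated), via monocoupled C31 enyne diol 17 (not isolated)
Conditions: K2CO3 (0.2 equiv), MeOH/THF (1:1), rt, argon, dark; then 8, Pd(PPh3)4 (10 mol %), CuI (20 mol %), Et3N, degassed, rt to 40 °C, dark
Reagents that add atoms: none
Why: Carbonate-catalysed methanolysis first frees both alkyne termini (16); zerovalent palladium then inserts into the C6–O bond of triflate 8, the copper acetylide formed from the terminal alkyne with CuI and Et3N transmetalates, and reductive elimination forms the C6–C7 bond, after which the same cycle joins a second molecule of 8 to the C31 monoadduct 17 at its remaining terminus. The closest known reaction type is the Sonogashira coupling of hindered 2,6,6-trimethylcyclohexenyl triflates with terminal enynes that is used for 7,8-didehydro carotenoid end groups, run here twofold after desilylation in the same flask. No ring is closed and no stereocentre is made: C3 and C4 of each ring arrive unchanged in 8, and the seven E double bonds arrive unchanged in 15. The step needs cross-coupling to outrun oxidative alkyne dimerisation, which strict exclusion of oxygen should secure, and it needs a single coupling site per ring, which is secured because the triflate sits only at C6 (the quaternary C1 allowed no other enol triflate) and the free hydroxyls are inert to the catalyst. Room temperature, darkness and the absence of acid or iodine should keep the 9E and 9'E bonds from equilibrating to the Z forms that acetylenic carotenoids reach easily. In one operation the step therefore forms both ring–chain bonds, completes the C40 skeleton and the conjugated system from C5 to C5', and releases the unprotected target.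

**Compound list**

1 | ketoisophorone (2,6,6-trimethylcyclohex-2-ene-1,4-dione) | CC1=CC(=O)CC(C)(C)C1=O | starting material
2 | (S)-phorenol, (4S)-4-hydroxy-2,6,6-trimethylcyclohex-2-en-1-one | CC1=C[C@@H](O)CC(C)(C)C1=O | intermediate
3 | (4S)-4-[(2-methoxypropan-2-yl)oxy]-2,6,6-trimethylcyclohex-2-en-1-one | CC1=C[C@@H](OC(C)(C)OC)CC(C)(C)C1=O | intermediate
4 | (1R,5S,6R)-5-[(2-methoxypropan-2-yl)oxy]-1,3,3-trimethyl-7-oxabicyclo[4.1.0]heptan-2-one | C[C@@]12O[C@@H]1[C@@H](OC(C)(C)OC)CC(C)(C)C2=O | intermediate
5 | (3S,4S)-3-hydroxy-4-[(2-methoxypropan-2-yl)oxy]-2,6,6-trimethylcyclohexan-1-one (C2 epimers) | CC1C(=O)C(C)(C)C[C@H](OC(C)(C)OC)[C@H]1O | intermediate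
6 | (3aS,7aS)-2,2,4,6,6-pentamethylhexahydro-1,3-benzodioxol-5-one (trans-fused, C4 epimers) | CC1C(=O)C(C)(C)C[C@@H]2OC(C)(C)O[C@@H]12 | intermediate
7 | (3aS,7aS)-2,2,4,6,6-pentamethyl-3a,6,7,7a-tetrahydro-1,3-benzodioxol-5-yl trifluoromethanesulfonate | CC1=C(OS(=O)(=O)C(F)(F)F)C(C)(C)C[C@@H]2OC(C)(C)O[C@@H]12 | intermediate
8 | (3S,4S)-3,4-dihydroxy-2,6,6-trimethylcyclohex-1-en-1-yl trifluoromethanesulfonate | CC1=C(OS(=O)(=O)C(F)(F)F)C(C)(C)C[C@H](O)[C@H]1O | intermediate
9 | (E)-3-methylpent-2-en-4-yn-1-ol | C#C/C(C)=C/CO | starting material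
10 | trimethyl{[(E)-3-methyl-5-(trimethylsilyl)pent-2-en-4-yn-1-yl]oxy}silane | C[Si](C)(C)C#C/C(C)=C/CO[Si](C)(C)C | intermediate
11 | (E)-3-methyl-5-(trimethylsilyl)pent-2-en-4-yn-1-ol | C[Si](C)(C)C#C/C(C)=C/CO | intermediate
12 | [(E)-5-bromo-3-methylpent-3-en-1-yn-1-yl]trimethylsilane | C[Si](C)(C)C#C/C(C)=C/CBr | intermediate
13 | diethyl [(E)-3-methyl-5-(trimethylsilyl)pent-2-en-4-yn-1-yl]phosphonate | CCOP(=O)(OCC)C/C=C(\C)C#C[Si](C)(C)C | intermediate
14 | (2E,4E,6E)-2,7-dimethylocta-2,4,6-trienedial | O=C/C(C)=C/C=C/C=C(C)/C=O | starting material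
15 | (3E,5E,7E,9E,11E,13E,15E)-3,7,12,16-tetramethyl-1,18-bis(trimethylsilyl)octadeca-3,5,7,9,11,13,15-heptaene-1,17-diyne | C[Si](C)(C)C#C/C(C)=C/C=C/C(C)=C/C=C/C=C(C)/C=C/C=C(\C)C#C[Si](C)(C)C | intermediate
16 | (3E,5E,7E,9E,11E,13E,15E)-3,7,12,16-tetramethyloctadeca-3,5,7,9,11,13,15-heptaene-1,17-diyne | C#C/C(C)=C/C=C/C(C)=C/C=C/C=C(C)/C=C/C=C(\C)C#C | intermediate
17 | (1S,2S)-3,5,5-trimethyl-4-[(3E,5E,7E,9E,11E,13E,15E)-3,7,12,16-tetramethyloctadeca-3,5,7,9,11,13,15-heptaene-1,17-diyn-1-yl]cyclohex-3-ene-1,2-diol | C#C/C(C)=C/C=C/C(C)=C/C=C/C=C(C)/C=C/C=C(\C)C#CC1=C(C)[C@H](O)[C@@H](O)CC1(C)C | intermediate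
18 | (all-E)-(3S,4S,3'S,4'S)-7,8,7',8'-tetradehydro-β,β-carotene-3,4,3',4'-tetrol | CC1=C(C#C/C(C)=C/C=C/C(C)=C/C=C/C=C(C)/C=C/C=C(\C)C#CC2=C(C)[C@H](O)[C@@H](O)CC2(C)C)C(C)(C)C[C@H](O)[C@H]1O | target

**Count and risks**

Total step count: 12. Longest linear sequence: 8 steps (steps 1–7, then step 12).

Steps most likely to fail:

1. Step 12. What may go wrong: copper-mediated oxidative dimerisation or oligomerisation of the free diyne, stalling after the first coupling at the hindered C6, and attack of methoxide at the sulfur of the triflate. The fallback sets out from 15 (with 8 as partner) and comes back at 18 without terminal alkyne, copper or methanol. Silicon-to-tin exchange on 15 with (Bu3Sn)2O and catalytic Bu4NF in THF at 60 °C should give (3E,5E,7E,9E,11E,13E,15E)-3,7,12,16-tetramethyl-1,18-bis(tributylstannyl)octadeca-3,5,7,9,11,13,15-heptaene-1,17-diyne F1. A twofold Stille coupling of F1 with 8 (2.4 equiv), Pd(PPh3)4 and LiCl in THF at 50 °C in the dark should then give 18.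

2. Step 6. What may go wrong: slow deprotonation at the hindered C5–H and β-elimination of the C4 oxygen from the enolate despite the ring constraint. The fallback avoids any enolate; it sets out from 6 and comes back at 18. Condensation of 6 with N2H4·H2O (Et3N, EtOH, 80 °C) should give the hydrazone (3aS,7aS)-5-hydrazinylidene-2,2,4,6,6-pentamethylhexahydro-1,3-benzodioxole F2. Barton iodination (I2, tetramethylguanidine, THF, 0 °C) should give the vinyl iodide (3aS,7aS)-5-iodo-2,2,4,6,6-pentamethyl-3a,6,7,7a-tetrahydro-1,3-benzodioxole F3, since only C5 carries a hydrogen that can be lost. Hydrolysis (AcOH/H2O/THF, 40 °C) should give (1S,2S)-4-iodo-3,5,5-trimethylcyclohex-3-ene-1,2-diol F4. F4 then takes the place of 8 under the conditions of step 12 to give 18.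

3. Step 11. What may go wrong: rotation about C9–C10 in the delocalised phosphonate carbanion (loss of the 9E geometry), Z-olefin formation at C11=C12, and incomplete second olefination. The fallback reverses the polarity so that the enyne is never deprotonated; it sets out from 11 and 14 and comes back at 15. Oxidation of 11 with MnO2 (CH2Cl2, rt) should give (E)-3-methyl-5-(trimethylsilyl)pent-2-en-4-ynal F5. Reduction of 14 with NaBH4 (MeOH, 0 °C) should give (2E,4E,6E)-2,7-dimethylocta-2,4,6-triene-1,8-diol F6. PBr3 (Et2O, 0 °C) should give (2E,4E,6E)-1,8-dibromo-2,7-dimethylocta-2,4,6-triene F7, and P(OEt)3 (100 °C) should give tetraethyl [(2E,4E,6E)-2,7-dimethylocta-2,4,6-triene-1,8-diyl]bis(phosphonate) F8. Twofold Horner–Wadsworth–Emmons reaction of F8 (NaN(SiMe3)2, THF, −78 to 0 °C) with F5 (2.2 equiv) should give 15.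

**Further compounds**

F1 | step 12 | (3E,5E,7E,9E,11E,13E,15E)-3,7,12,16-tetramethyl-1,18-bis(tributylstannyl)octadeca-3,5,7,9,11,13,15-heptaene-1,17-diyne | CCCC[Sn](CCCC)(CCCC)C#C/C(C)=C/C=C/C(C)=C/C=C/C=C(C)/C=C/C=C(\C)C#C[Sn](CCCC)(CCCC)CCCC
F2 | step 6 | (3aS,7aS)-5-hydrazinylidene-2,2,4,6,6-pentamethylhexahydro-1,3-benzodioxole | CC1C(=NN)C(C)(C)C[C@@H]2OC(C)(C)O[C@@H]12
F3 | step 6 | (3aS,7aS)-5-iodo-2,2,4,6,6-pentamethyl-3a,6,7,7a-tetrahydro-1,3-benzodioxole | CC1=C(I)C(C)(C)C[C@@H]2OC(C)(C)O[C@@H]12
F4 | step 6 | (1S,2S)-4-iodo-3,5,5-trimethylcyclohex-3-ene-1,2-diol | CC1=C(I)C(C)(C)C[C@H](O)[C@H]1O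
F5 | step 11 | (E)-3-methyl-5-(trimethylsilyl)pent-2-en-4-ynal | C[Si](C)(C)C#C/C(C)=C/C=O
F6 | step 11 | (2E,4E,6E)-2,7-dimethylocta-2,4,6-triene-1,8-diol | OC/C(C)=C/C=C/C=C(C)/CO
F7 | step 11 | (2E,4E,6E)-1,8-dibromo-2,7-dimethylocta-2,4,6-triene | BrC/C(C)=C/C=C/C=C(C)/CBr
F8 | step 11 | tetraethyl [(2E,4E,6E)-2,7-dimethylocta-2,4,6-triene-1,8-diyl]bis(phosphonate) | CCOP(=O)(OCC)C/C(C)=C/C=C/C=C(C)/CP(=O)(OCC)OCC
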